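**Strategy.** Longipinane numbering is used (C1 ketone, C2=C3, cyclobutane C4–C5–C11–C10, C6 gem-dimethyl, C7 and C9 ester carbons). The route rests on disconnecting the enone ring C1–C2–C3–C4–C5–C11 at C1–C11 and C4–C5. Because C10 ties C4 to C11, a 3-methylcyclobutenone on quaternary C10 of a cycloheptene can add its C1–C4 σ-bond across the ring olefin C5=C11. This rhodium-catalysed carboacylation closes the cyclohexenone and the cyclobutane in one operation, sets C4, C5 and C11, and delivers the target directly. The precursor is a monocyclic cycloheptene diester made from a furan [4+3] adduct by ring opening, resolution, Claisen rearrangement and 1,3-anti diol monoesterification.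

Key step: step 9

Remark: the labels C1–C11 are kept for the same atoms in every intermediate; 1, 2, 8, 13, 15 and 17 are taken as commercial. Stereodescriptors in names were assigned by hand; the SMILES are authoritative.

**Step 1**
Reactants: 1 3-bromo-3-methylbutan-2-one; 2 3-methylfuran
Product: 4 rac-(1S,5S)-2,2,6-trimethyl-8-oxabicyclo[3.2.1]oct-6-en-3-one, via oxyallyl cation 3 (not isolated)
Conditions: Et3N, CF3CH2OH, 2 (3 equiv), 0 °C → rt
Reagents that add atoms: none
Why: Loss of HBr from 1 gives oxyallyl cation 3, which adds to the furan in a [4+3] cycloaddition (cis bridge, racemic); the hindered CMe2 terminus should bond to the furan α-carbon remote from the methyl group, and the minor regioisomer is removed by chromatography.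

**Step 2**
Reactants: 4
Product: 6 rac-6-hydroxy-4,7,7-trimethylcyclohepta-2,4-dien-1-one, via silyl ether 5 (not isolated)
Conditions: TMSOTf, Et3N, CH2Cl2, −78 → 0 °C; then 1 M HCl, THF, 0 °C
Reagents that add atoms: trimethylsilyl trifluoromethanesulfonate, C[Si](C)(C)OS(=O)(=O)C(F)(F)F (silyl group of 5 only, absent from 6)
Why: The ketone can enolise only towards C8, and silyl-triflate-assisted β-elimination of the bridging oxygen (E1cB-type ring opening) gives the C5 silyl ether of the dienone, which dilute acid cleaves without touching the C5 stereocentre.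

**Step 3**
Reactants: 6
Product: 7 (6S)-6-hydroxy-4,7,7-trimethylcyclohepta-2,4-dien-1-one
Conditions: Burkholderia cepacia lipase, vinyl acetate, MTBE, 30 °C, run past half conversion
Reagents that add atoms: none
Why: Lipase-catalysed acyl transfer is a kinetic resolution; by the empirical size rule for secondary alcohols (large CMe2 side, medium vinyl side) the (R)-alcohol should be acetylated and the (S)-alcohol recovered.

**Step 4**
Reactants: 7; 8 N,N-dimethylacetamide dimethyl acetal
Product: 10 2-[(1R)-1,4,4-trimethyl-5-oxocyclohepta-2,6-dien-1-yl]-N,N-dimethylacetamide, via ketene N,O-acetal 9 (not isolated)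
Conditions: 8 (4 equiv), toluene, 130 °C, sealed tube
Reagents that add atoms: none
Why: Eschenmoser–Claisen rearrangement; the [3,3] shift of 9 is suprafacial across the ring olefin, so the C5–O configuration is transferred to the new quaternary centre C10 while the olefin moves to C5=C11.

**Step 5**
Reactants: 10
Product: 12 2-[(1R,7R)-7-hydroxy-1,4,4-trimethyl-5-oxocyclohept-2-en-1-yl]-N,N-dimethylacetamide, via boronate 11 (not isolated)
Conditions: CuCl (5 mol %), NaOt-Bu (8 mol %), Josiphos-type bisphosphine (6 mol %, antipode matched to the substrate), B2pin2, MeOH, THF, rt; then NaBO3·4H2O, THF–H2O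
Reagents that add atoms: bis(pinacolato)diboron, CC1(C)OB(OC1(C)C)B1OC(C)(C)C(C)(C)O1 (boron of 11 only); sodium perborate, [Na+].[O-]OB=O (hydroxyl oxygen of 12)
Why: Copper-catalysed conjugate borylation of the enone and stereoretentive oxidation give the β-hydroxy ketone; the chiral ligand, matched with attack anti to the acetamide arm on C10, places the C9 oxygen trans to that arm.

**Step 6**
Reactants: 12; 13 (2E)-2-methylbut-2-enal
Product: 14 (1R,2R,6R)-2-[2-(dimethylamino)-2-oxoethyl]-6-hydroxy-2,5,5-trimethylcyclohept-3-en-1-yl (2E)-2-methylbut-2-enoate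
Conditions: SmI2 (30 mol %), 13 (8 equiv), THF, −10 °C, dark
Reagents that add atoms: none
Why: Evans–Tishchenko reduction; the samarium-bound hemiacetal of the C9 alcohol with 13 delivers hydride intramolecularly to the C7 ketone through a chair transition state, which sets the 1,3-anti C7 alcohol and leaves the oxidised aldehyde as the C9 tiglate.

**Step 7**
Reactants: 14; 15 3-methylbut-2-enoyl chloride
Product: 16 (1R,2R,6R)-2-[2-(dimethylamino)-2-oxoethyl]-2,5,5-trimethyl-6-[(3-methylbut-2-enoyl)oxy]cyclohept-3-en-1-yl (2E)-2-methylbut-2-enoate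
Conditions: pyridine, DMAP (cat.), CH2Cl2, 0 °C → rt
Reagents that add atoms: none
Why: DMAP-catalysed acylation of the hindered C7 alcohol; pyridine is too weak a base to deconjugate the senecioyl unit through its vinylketene.

**Step 8**
Reactants: 16; 17 propyne
Product: 20 (1R,2S,6R)-2,5,5-trimethyl-6-[(3-methylbut-2-enoyl)oxy]-2-(2-methyl-4-oxocyclobut-2-en-1-yl)cyclohept-3-en-1-yl (2E)-2-methylbut-2-enoate (both epimers at the cyclobutenone sp3 carbon C4), via keteniminium triflate 18 (not isolated), via cyclobuteniminium triflate 19 (not isolated)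
Conditions: Tf2O, 2,4,6-collidine, 17 (excess), ClCH2CH2Cl, −20 → 60 °C, sealed tube; then aq. NaHCO3
Reagents that add atoms: water, O (carbonyl oxygen of 20); trifluoromethanesulfonic anhydride, O=S(=O)(OS(=O)(=O)C(F)(F)F)C(F)(F)F (counter-ion of 18 and 19 only)
Why: Amide activation gives keteniminium salt 18, whose [2+2] cycloaddition with propyne (terminal carbon to the iminium carbon) and hydrolysis give the 3-methyl-4-substituted cyclobutenone; the esters and the hindered or electron-poor olefins should not react with 18.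

**Step 9**
Reactants: 20
Product: 22 target CNP0277258.1 (C9 tiglate, C7 senecioate of the longipin-2-en-1-one core), via rhodacyclopentenone 21 (not isolated)
Conditions: [Rh(C2H4)2Cl]2 (5 mol %), P(3,5-(CF3)2C6H3)3 (12 mol %), 1,4-dioxane, 90 °C
Reagents that add atoms: none
Why: Proposed new method: monovalent rhodium should insert into the acyl–C4 bond of the cyclobutenone to give rhodacycle 21 (an η4-vinylketene in its other form); the C5=C11 olefin on the same quaternary carbon then inserts into the Rh–acyl bond (C1–C11), and allyl–alkyl reductive elimination from the resulting five-membered rhodacycle forms C4–C5. The closest known reactions are the rhodium-catalysed carboacylation of tethered olefins by C–C activation of cyclobutanones and benzocyclobutenones and the rhodium-catalysed [4+2] coupling of cyclobutenones with strained olefins; new here is the one-carbon tether, which makes the second bond a cyclobutane bond, a reductive elimination so far known from metallacyclopentanes in iron- and nickel-catalysed [2+2] reactions. The six-membered enone ring closes by migratory insertion onto the proximal olefin carbon C11, and the four-membered ring closes by reductive elimination between C5 and the γ-terminus C4. C4, C5 and C11 are all fixed by C10, since both bonds must form on the olefin face that carries the cyclobutenone and the bridged product can only be cis; C4 is sp2 in the vinylketene form, so both epimers of 20 converge. The step needs olefin insertion to outrun decarbonylation and needs coupling at C4, not at the α-carbon C2 (which would give the cyclobutanone isomer). β-Hydride loss is disfavoured because C5 is flanked by quaternary C6 and the C11 hydrogen is held anti to rhodium in the metallacycle, and the ester olefins are remote and electron-poor.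

**Compound list**
1 | 3-bromo-3-methylbutan-2-one | CC(=O)C(C)(C)Br | starting material
2 | 3-methylfuran | Cc1ccoc1 | starting material
3 | 1,1-dimethyl-2-oxidoallyl cation | C[C+](C)C([O-])=C | intermediate (not isolated)
4 | rac-(1S,5S)-2,2,6-trimethyl-8-oxabicyclo[3.2.1]oct-6-en-3-one (racemate, enantiomer carried forward drawn) | CC1=C[C@@H]2O[C@H]1CC(=O)C2(C)C | intermediate
5 | rac-4,7,7-trimethyl-6-(trimethylsilyloxy)cyclohepta-2,4-dien-1-one | C[Si](C)(C)OC1C=C(C)C=CC(=O)C1(C)C | intermediate (not isolated)
6 | rac-6-hydroxy-4,7,7-trimethylcyclohepta-2,4-dien-1-one | O=C1C=CC(C)=CC(O)C1(C)C | intermediate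
7 | (6S)-6-hydroxy-4,7,7-trimethylcyclohepta-2,4-dien-1-one | O=C1C=CC(C)=C[C@H](O)C1(C)C | intermediate
8 | N,N-dimethylacetamide dimethyl acetal | CC(OC)(OC)N(C)C | starting material
9 | 1-(dimethylamino)vinyl ether of 7 (ketene N,O-acetal) | C=C(N(C)C)O[C@H]1C=C(C)C=CC(=O)C1(C)C | intermediate (not isolated)
10 | 2-[(1R)-1,4,4-trimethyl-5-oxocyclohepta-2,6-dien-1-yl]-N,N-dimethylacetamide | O=C1C=C[C@](C)(CC(=O)N(C)C)C=CC1(C)C | intermediate
11 | C9 pinacolboronate of 10 (boron trans to the acetamide arm) | O=C1C[C@@H](B2OC(C)(C)C(C)(C)O2)[C@](C)(CC(=O)N(C)C)C=CC1(C)C | intermediate (not isolated)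
12 | 2-[(1R,7R)-7-hydroxy-1,4,4-trimethyl-5-oxocyclohept-2-en-1-yl]-N,N-dimethylacetamide | O=C1C[C@@H](O)[C@](C)(CC(=O)N(C)C)C=CC1(C)C | intermediate
13 | (2E)-2-methylbut-2-enal | C/C=C(\C)C=O | starting material
14 | (1R,2R,6R)-2-[2-(dimethylamino)-2-oxoethyl]-6-hydroxy-2,5,5-trimethylcyclohept-3-en-1-yl (2E)-2-methylbut-2-enoate | O[C@@H]1C[C@@H](OC(=O)/C(C)=C/C)[C@](C)(CC(=O)N(C)C)C=CC1(C)C | intermediate
15 | 3-methylbut-2-enoyl chloride | CC(C)=CC(=O)Cl | starting material
16 | (1R,2R,6R)-2-[2-(dimethylamino)-2-oxoethyl]-2,5,5-trimethyl-6-[(3-methylbut-2-enoyl)oxy]cyclohept-3-en-1-yl (2E)-2-methylbut-2-enoate | CC(C)=CC(=O)O[C@@H]1C[C@@H](OC(=O)/C(C)=C/C)[C@](C)(CC(=O)N(C)C)C=CC1(C)C | intermediate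
17 | propyne | CC#C | starting material
18 | keteniminium triflate from 16 | CC(C)=CC(=O)O[C@@H]1C[C@@H](OC(=O)/C(C)=C/C)[C@](C)(C=C=[N+](C)C)C=CC1(C)C.[O-]S(=O)(=O)C(F)(F)F | intermediate (not isolated)
19 | cyclobuteniminium triflate (N,N-dimethyliminium of 20) | CC(C)=CC(=O)O[C@@H]1C[C@@H](OC(=O)/C(C)=C/C)[C@](C)(C2C(=[N+](C)C)C=C2C)C=CC1(C)C.[O-]S(=O)(=O)C(F)(F)F | intermediate (not isolated)
20 | (1R,2S,6R)-2,5,5-trimethyl-6-[(3-methylbut-2-enoyl)oxy]-2-(2-methyl-4-oxocyclobut-2-en-1-yl)cyclohept-3-en-1-yl (2E)-2-methylbut-2-enoate, epimers at cyclobutenone C4 | CC(C)=CC(=O)O[C@@H]1C[C@@H](OC(=O)/C(C)=C/C)[C@](C)(C2C(=O)C=C2C)C=CC1(C)C | intermediate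
21 | rhodacyclopentenone from insertion of rhodium into the acyl–C4 bond of 20 (phosphine ligands omitted) | CC(C)=CC(=O)O[C@@H]1C[C@@H](OC(=O)/C(C)=C/C)[C@](C)(C2[Rh](Cl)C(=O)C=C2C)C=CC1(C)C | intermediate (not isolated)
22 | target CNP0277258.1 | C/C=C(\C)C(=O)O[C@@H]1C[C@@H](OC(=O)C=C(C)C)C(C)(C)[C@@H]2[C@H]3C(=O)C=C(C)[C@@H]2[C@]31C | target

**Total step count:** 9. **Longest linear sequence:** 9 steps (from 1 and 2).

**Steps most likely to fail**

1. **Step 9 (proposed new method).** The olefin may fail to insert before the rhodacycle loses CO, or reductive elimination may occur at the α-terminus of the allyl–rhodium unit, or the catalyst may not turn over.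

   Fallback (known reaction types only; sets out from 4, returns at 22). The same two bonds are made by a tethered intramolecular Diels–Alder reaction, and C10 is made quaternary afterwards.
   - Nickel-catalysed hydroalumination of the strained olefin of 4 (Ni(cod)2, dppb, excess i-Bu2AlH, toluene) should deliver hydride to C10 on the exo face, expel the C5–O bond and reduce the ketone. This gives rac-4,7,7-trimethylcyclohept-5-ene-1,3-diol F1 (C9–OH and C10–H cis; the C7 epimers are inconsequential).
   - Lipase and vinyl acetate acetylate the C9–OH of the unwanted enantiomer and leave the scalemic diol F2.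
   - The less hindered C9–OH is esterified with 15 (pyridine, DMAP) to the C9 mono-senecioate F3, and the C7–OH is silylated (TBSOTf, 2,6-lutidine) to the silyl ether F4.
   - LiN(i-Pr)2 and Me3SiCl (THF, −78 °C) give the silyl ketene acetal diene F5. On heating (toluene, 160 °C) it should add to C5=C11 through the O–C9–C10 tether, forming C1–C11 and C4–C5 on the face of the C9 oxygen, to give the cyclic silyl ortho ester F6. 1 M HCl then releases the bicyclic hydroxy enone F7.
   - Oxidation with 1,1,1-triacetoxy-1,1-dihydro-1,2-benziodoxol-3(1H)-one gives the diketone F8, and DBU eliminates the β-silyloxy group to the bis-enone F9.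
   - NBS/AIBN brominates the γ-methylene C4 to the bromide F10. LiN(i-Pr)2 forms the α′-enolate at C10, whose intramolecular alkylation closes the cyclobutane and gives the tricyclic longipina-2,7-diene-1,9-dione F11.
   - Copper-catalysed conjugate borylation of the C7=C8 enone (C7 boronate F12) and perborate oxidation give the C7 hydroxy ketone F13.
   - Evans–Tishchenko reduction with 3-methylbut-2-enal (SmI2 cat.) gives the C7 senecioate with the anti C9 alcohol F14, and (E)-2-methylbut-2-enoyl chloride (pyridine, DMAP) gives 22.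

2. **Step 6.** Hydride transfer from the hemiacetal of a conjugated aldehyde may be too slow, and the acyl group may migrate between the 1,3-oxygens.

   Fallback (sets out from 12, returns at 16). Evans–Tishchenko reduction with acetaldehyde (SmI2 cat.) gives the C9 acetate with free C7 alcohol F15. Acylation with 15 (pyridine, DMAP) gives the C9 acetate C7 senecioate F16. Mg(OMe)2 in MeOH at 0 °C removes the acetate in preference to the conjugated ester and gives the C9 alcohol F17. (E)-2-Methylbut-2-enoyl chloride (pyridine, DMAP) then gives 16.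

3. **Step 3.** Acyl transfer at a carbinol flanked by a quaternary carbon may be too slow or poorly enantioselective.

   Fallback (sets out from 6, returns at 7). Aerobic oxidative kinetic resolution with Pd(nbd)Cl2 and (−)-sparteine or its (+)-surrogate (O2, toluene, 80 °C), using whichever diamine antipode oxidises the (R)-alcohol to the achiral dione, leaves 7. No new compound lies on the way.

**Further compounds**
F1 | step 9 | rac-4,7,7-trimethylcyclohept-5-ene-1,3-diol (3-OH and 4-H cis, epimers at C1; C3 = C9 and C4 = C10 of the route numbering) | O[C@H]1CC(O)C(C)(C)C=C[C@@H]1C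
F2 | step 9 | scalemic diol, enantiomer of F1 as drawn | O[C@H]1CC(O)C(C)(C)C=C[C@@H]1C
F3 | step 9 | C9 mono-senecioate of F2 | CC(C)=CC(=O)O[C@H]1CC(O)C(C)(C)C=C[C@@H]1C
F4 | step 9 | C7 tert-butyldimethylsilyl ether of F3 | CC(C)=CC(=O)O[C@H]1CC(O[Si](C)(C)C(C)(C)C)C(C)(C)C=C[C@@H]1C
F5 | step 9 | trimethylsilyl ketene acetal diene from F4 | C=C(C)C=C(O[Si](C)(C)C)O[C@H]1CC(O[Si](C)(C)C(C)(C)C)C(C)(C)C=C[C@@H]1C
F6 | step 9 | cyclic silyl ortho ester, Diels–Alder adduct of F5 | C[Si](C)(C)O[C@@]12C=C(C)C[C@H]3[C@@H]1[C@H](C)[C@@H](O2)CC(O[Si](C)(C)C(C)(C)C)C3(C)C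
F7 | step 9 | bicyclic hydroxy enone (C1 enone, C9–OH, C7–OTBS, cis ring fusion C5–C11) | O=C1C=C(C)C[C@H]2[C@@H]1[C@H](C)[C@@H](O)CC(O[Si](C)(C)C(C)(C)C)C2(C)C
F8 | step 9 | C1,C9 diketone from F7 | O=C1C=C(C)C[C@H]2[C@@H]1[C@H](C)C(=O)CC(O[Si](C)(C)C(C)(C)C)C2(C)C
F9 | step 9 | bis-enone (C1 enone and C9 ketone with C7=C8) | O=C1C=C(C)C[C@H]2[C@@H]1[C@H](C)C(=O)C=CC2(C)C
F10 | step 9 | C4 bromide of F9 (epimers at C4) | O=C1C=C(C)C(Br)[C@H]2[C@@H]1[C@H](C)C(=O)C=CC2(C)C
F11 | step 9 | longipina-2,7-diene-1,9-dione | O=C1C=CC(C)(C)[C@@H]2[C@H]3C(=O)C=C(C)[C@@H]2[C@]31C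
F12 | step 9 | C7 pinacolboronate of the C9 ketone | O=C1C[C@@H](B4OC(C)(C)C(C)(C)O4)C(C)(C)[C@@H]2[C@H]3C(=O)C=C(C)[C@@H]2[C@]31C
F13 | step 9 | 7-hydroxylongipin-2-ene-1,9-dione (C7–OH on the face of the enone bridge) | O=C1C[C@@H](O)C(C)(C)[C@@H]2[C@H]3C(=O)C=C(C)[C@@H]2[C@]31C
F14 | step 9 | C7 senecioate C9 alcohol (22 without the tigloyl group) | O[C@@H]1C[C@@H](OC(=O)C=C(C)C)C(C)(C)[C@@H]2[C@H]3C(=O)C=C(C)[C@@H]2[C@]31C
F15 | step 6 | C9 acetate C7 alcohol analogue of 14 | O[C@@H]1C[C@@H](OC(C)=O)[C@](C)(CC(=O)N(C)C)C=CC1(C)C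
F16 | step 6 | C9 acetate C7 senecioate | CC(C)=CC(=O)O[C@@H]1C[C@@H](OC(C)=O)[C@](C)(CC(=O)N(C)C)C=CC1(C)C
F17 | step 6 | C9 alcohol C7 senecioate | CC(C)=CC(=O)O[C@@H]1C[C@@H](O)[C@](C)(CC(=O)N(C)C)C=CC1(C)C
F0 | step 3 | none | none
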